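3 questions stood for one flask: 47 mM substrate, 0.950 equiv of reagent in the second phase, 2.0 h.

| setting | Wednesday's | Thursday's | Monday's | flask |
|---|---|---|---|---|
| substrate | 24 mM | 35 mM | 47 mM | 47 mM |
| reagent in the second phase | 0.95 equiv | 0.95 equiv | 1.9 equiv | 0.950 equiv |
| remark | run made earlier | run made earlier | run made earlier |  |
| time |  |  |  | 2.0 h |
| volume of the second phase over the first |  |  |  | 1.0 |

| run | time / h | target / % | substrate / % |
|---|---|---|---|
| Wednesday's | 0.667 | 1.0 | 99.3 |
| Wednesday's | 1.33 | 4.6 | 97.4 |
| Wednesday's | 2.00 | 4.3 | 96.2 |
| Wednesday's | 2.50 | 6.4 | 92.5 |
| Thursday's | 0.667 | 2.3 | 98.4 |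
| Thursday's | 1.33 | 3.9 | 96.5 |
| Thursday's | 2.00 | 6.6 | 93.7 |
| Thursday's | 2.50 | 7.7 | 90.5 |
| Monday's | 0.200 | 1.0 | 99.4 |
| Monday's | 0.417 | 1.0 | 99.1 |
| Monday's | 1.00 | 6.5 | 93.8 |
| Monday's | 2.50 | 18.0 | 77.3 |

(standard deviation of a reading: 0.5 percentage points)

- in the second phase: reagent in the second phase; everything else is in the first
- charges count per volume of the first phase; a concentration in a rate is the amount of a species over the volume of its own phase; every rate counts per litre of the first phase
- the earlier runs hold the two phases in the same ratio of volumes as the flask asked about

- zeta: doubling the amount of reagent in the second phase, all else as stated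
- beta: doubling the transfer coefficient of the reagent in the second phase, all else as stated

- amount of target at 2.0 h, in percent of the substrate charged
- the change that raises the amount of target at 2.0 h, in percent of the substrate charged most ("none" if none brings more than 2 percentage points) (zeta / beta / none)
- amount of target at 2.0 h, in percent of the substrate charged, after zeta

I supposed that each substrate molecule turns to target at a rate proportional to the reagent that has crossed, and that this reagent follows the reagent charged. I therefore replaced the curves by their means and carried one number: the fraction of substrate made into target by 2.00 h per molar of reagent charged, w = 1.94 /M, read from Wednesday's and Thursday's runs pooled. Thursday's substrate averaged about 96.8 % of its charge up to that time, so holding it at its charge errs by about 3.15 % in that run. The flask charges 44.6 mM of reagent, so I expected 8.68 %. Zeta doubles the charge, so the same rule gave 17.4 %; for beta the readings gave me no figure.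

The forecast said 7.6 %, with zeta best at 14.2 %, taking “about half of Monday's 2 h target”, below my figure.

The flask gave 8.42 %. Zeta was best, gaining 6.4 percentage points against 2 points for beta, and reached 14.8 %, which is 2.5 points below my rule.

    reagent in the reaction phase ⇌ reagent in the second phase, rate k1*([reagent in the reaction phase] - [reagent in the second phase]/K1) per volume of the first phase (partition coefficient = 0.820, kL = 0.530 /h)
    substrate + reagent in the reaction phase → target (k = 3.50 /M/h)
    reagent in the reaction phase + target → over-reacted product (k = 5.70 /M/h)
    substrate → decomposition product (k = 9.00 × 10⁻⁵ /h)

A neighbouring flask held 19 mM substrate at the same 0.950 equiv, so it charged 18.1 mM of reagent, and w gave 3.50 % for it. That neighbouring flask made 3.88 % of target at 2.00 h, with 96.0 % of its substrate left.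

The readings were generated by integration from invented constants, and the scatter is random.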